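**Retrosynthetic overview**

1. The target is a spiro-linked dimer of 14-hydroxytaxodione whose halves belong to opposite enantiomeric series. The dihydrofuran is cut at O-14′–C-7 (oxa-1,6-addition to a C-7 quinone methide) and at C-7–C-7′ (1,6-Michael addition), which leads back to the two enantiomers of one monomer.
2. Monomer: ring C is built first as a hexasubstituted benzene. Rings B and A are then closed in one operation by intramolecular Diels–Alder reaction of an o-quinodimethane released from a benzocyclobutene, forming C-6–C-7 (C-6′–C-7′ in the mirror-image half) and C-5–C-10.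
3. Enabling feature: ring B is fused to the six-membered carbocycle C along C-8–C-9, so C-7/C-8/C-9/C-10 is a latent o-quinodimethane. The C-6 oxygen marks the dienophile carbon (enol ether C-5=C-6), C-1 to C-4 of ring A form the four-atom tether, and C-20 is carried as a nitrile.
4. Ring order: C, temporary cyclobutene, B and A together (key step), dihydrofuran after the union. The racemic monomer is resolved once and both enantiomers are used.

Key step: step 12

Remark: the spiro half of the given structure is 5S,10S and the quinone-methide half is 5′R,10′R, so dimerizing one enantiomer cannot give it; the monomer is therefore made racemic and resolved.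
Naming: abietane numbering is used; primed locants denote the quinone-methide half; compounds named rac are racemates whose SMILES show one enantiomer; ξ marks a centre that is a mixture and is erased later.

**Route**

Step 1
Reactants: 1 1,2,4-trimethoxybenzene
Product: 2 2-(2,3,6-trimethoxyphenyl)propan-2-ol
Conditions: n-BuLi, THF, 0 °C to rt; acetone, −78 °C to rt; H2O
Reagents that add atoms: acetone, CC(C)=O
Why: Directed ortho-metalation takes place at C-3, between two methoxy groups, and the aryllithium adds to acetone (1,2-addition).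

Step 2
Reactants: 2 2-(2,3,6-trimethoxyphenyl)propan-2-ol
Product: 3 2-isopropyl-1,3,4-trimethoxybenzene
Conditions: Et3SiH, CF3CO2H, CH2Cl2, 0 °C to rt
Reagents that add atoms: none
Why: Ionic hydrogenation: the tertiary benzylic cation formed in acid is reduced by hydride transfer from the silane.

Step 3
Reactants: 3 2-isopropyl-1,3,4-trimethoxybenzene
Product: 4 1-bromo-3-isopropyl-2,4,5-trimethoxybenzene
Conditions: N-bromosuccinimide, MeCN, 0 °C
Reagents that add atoms: N-bromosuccinimide, O=C1CCC(=O)N1Br
Why: Electrophilic aromatic bromination should go to the ring position ortho to one methoxy group and para to another (the future C-8), as in the parent 1,2,4-trimethoxybenzene, and not to the position para to the isopropyl group.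

Step 4
Reactants: 4 1-bromo-3-isopropyl-2,4,5-trimethoxybenzene
Product: 5 2-bromo-4-isopropyl-3,5,6-trimethoxybenzaldehyde
Conditions: Cl2CHOCH3, TiCl4, CH2Cl2, −10 °C; H2O
Reagents that add atoms: dichloromethyl methyl ether, COC(Cl)Cl; water, O
Why: Rieche formylation at the only remaining ring hydrogen (the future C-9), which is activated by the ortho methoxy group.

Step 5
Reactants: 5 2-bromo-4-isopropyl-3,5,6-trimethoxybenzaldehyde
Product: 6 2-(2-bromo-4-isopropyl-3,5,6-trimethoxyphenyl)acetonitrile
Conditions: TosMIC, KOt-Bu, DME, −40 °C; MeOH, reflux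
Reagents that add atoms: p-toluenesulfonylmethyl isocyanide (TosMIC), Cc1ccc(cc1)S(=O)(=O)C[N+]#[C-]
Why: Van Leusen reductive cyanation converts the aldehyde into the homologous nitrile in one operation (ArCHO to ArCH2CN).

Step 6
Reactants: 6 2-(2-bromo-4-isopropyl-3,5,6-trimethoxyphenyl)acetonitrile
Product: 7 rac-2-(2-bromo-4-isopropyl-3,5,6-trimethoxyphenyl)propanenitrile
Conditions: LiN(i-Pr)2, THF, −78 °C; CH3I
Reagents that add atoms: iodomethane, CI
Why: Alkylation of the benzylic nitrile anion; the methyl group introduced here becomes C-7, and the two ortho substituents disfavour a second methylation.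

Step 7
Reactants: 8 isobutyronitrile (2-methylpropanenitrile); 9 1,3-dibromopropane
Product: 10 5-bromo-2,2-dimethylpentanenitrile
Conditions: LiN(i-Pr)2, THF, −78 °C; 9 (3 equiv), −78 °C to rt
Reagents that add atoms: none
Why: SN2 alkylation of the lithiated nitrile, with excess dibromide to suppress double substitution, sets up C-4 with its gem-dimethyl group and C-1 to C-3.

Step 8
Reactants: 10 5-bromo-2,2-dimethylpentanenitrile
Product: 11 5-bromo-2,2-dimethylpentanal
Conditions: i-Bu2AlH, CH2Cl2, −78 °C; aq. HCl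
Reagents that add atoms: water, O
Why: Partial reduction of the nitrile to the aluminium aldimine, hydrolysed on work-up to the non-enolizable aldehyde (future C-5).

Step 9
Reactants: 11 5-bromo-2,2-dimethylpentanal
Product: 12 benzyl 6-bromo-3,3-dimethylhex-1-enyl ether (E/Z mixture)
Conditions: [Ph3PCH2OCH2Ph]Cl, KN(SiMe3)2, THF, 0 °C; 11, −78 °C to rt
Reagents that add atoms: (benzyloxymethyl)triphenylphosphonium chloride, [Cl-].c1ccccc1COC[P+](c1ccccc1)(c1ccccc1)c1ccccc1
Why: Wittig olefination with an alkoxymethylene ylide gives the benzyl enol ether that serves as dienophile (C-5=C-6) and carries the C-6 oxygen; the alkene geometry is irrelevant because C-6 ends as a ketone.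

Step 10
Reactants: 7 rac-2-(2-bromo-4-isopropyl-3,5,6-trimethoxyphenyl)propanenitrile; 12 benzyl 6-bromo-3,3-dimethylhex-1-enyl ether
Product: 13 rac-8-(benzyloxy)-2-(2-bromo-4-isopropyl-3,5,6-trimethoxyphenyl)-2,6,6-trimethyloct-7-enenitrile (E/Z mixture)
Conditions: LiN(i-Pr)2, THF/DMPU, −78 °C; 12, −78 °C to rt
Reagents that add atoms: none
Why: SN2 alkylation of the tertiary benzylic nitrile anion with the primary bromide creates the quaternary carbon (future C-10) that carries the nitrile, the tether and the methyl group needed in step 11.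

Step 11
Reactants: 13 rac-8-(benzyloxy)-2-(2-bromo-4-isopropyl-3,5,6-trimethoxyphenyl)-2,6,6-trimethyloct-7-enenitrile
Product: 14 rac-7-[6-(benzyloxy)-4,4-dimethylhex-5-en-1-yl]-3-isopropyl-2,4,5-trimethoxybicyclo[4.2.0]octa-1,3,5-triene-7-carbonitrile
Conditions: Pd(OAc)2 (cat.), P(t-Bu)3·HBF4 (cat.), K2CO3, DMF, 140 °C
Reagents that add atoms: none
Why: Pd-catalysed C(sp3)–H arylation to a benzocyclobutene: oxidative addition of the C–Br bond to zerovalent palladium, carbonate-assisted metalation of the methyl group on the quaternary benzylic carbon and C–C reductive elimination from the five-membered palladacycle close the four-membered ring; the quaternary carbon rules out β-hydride elimination and the primary C–H bond reacts in preference to the chain methylene.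

Step 12
Reactants: 14 rac-7-[6-(benzyloxy)-4,4-dimethylhex-5-en-1-yl]-3-isopropyl-2,4,5-trimethoxybicyclo[4.2.0]octa-1,3,5-triene-7-carbonitrile
Product: 16 rac-6ξ-(benzyloxy)-11,12,14-trimethoxyabieta-8,11,13-triene-20-nitrile (trans A/B; H-5 α; C-20 β), via o-quinodimethane 15 (not isolated)
Conditions: 1,2-dichlorobenzene (0.01 M, degassed), 180 °C
Reagents that add atoms: none
Why: On heating, the cyclobutene ring of 14 opens by thermal conrotatory 4π electrocyclic ring opening (release of the four-membered-ring strain pays for the loss of aromaticity) to the o-quinodimethane 15, whose C-7/C-8/C-9/C-10 diene is trapped at once by the tethered enol ether in an intramolecular Diels–Alder reaction that forms C-6–C-7 and C-5–C-10 and restores the aromatic ring C. The closest known reaction type is the thermolysis of 1-cyano-1-alkylbenzocyclobutenes to angularly functionalized octahydrophenanthrenes. Ring B is closed by the [4+2] cycloaddition itself (both new bonds lie in it) and ring A is the tether ring, closed by the C-5–C-10 bond (type 1 intramolecular Diels–Alder reaction, four-atom tether). The new stereocentres C-10 (quaternary) and C-5 are set relative to each other by the transition state: with the chain rotating outward in the ring opening, a chair-like exo arrangement of the tether should give the trans A/B fusion; C-6 is a mixture that is erased later, any cis isomer is corrected once C-5 lies next to the C-6 ketone (step 16), and the product is racemic by design because both enantiomers are used. The step needs the cycloaddition to outrun [1,5]-hydrogen shift and dimerization of the o-quinodimethane and needs the chain on the outside of the diene; the nitrile (no hydrogen to shift, small enough to sit inside, later the C-20 methyl), high dilution, the gem-dimethyl group and the electron-rich enol ether matched to the cyano-substituted diene secure this, and the tether fixes the regiochemistry.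

Step 13
Reactants: 16 rac-6ξ-(benzyloxy)-11,12,14-trimethoxyabieta-8,11,13-triene-20-nitrile
Product: 17 rac-6ξ-(benzyloxy)-11,12,14-trimethoxyabieta-8,11,13-trien-20-al
Conditions: i-Bu2AlH, toluene, 0 °C to rt; aq. HCl
Reagents that add atoms: water, O
Why: Partial reduction of the hindered angular nitrile to the aldimine and hydrolysis; the quaternary C-10 cannot epimerize.

Step 14
Reactants: 17 rac-6ξ-(benzyloxy)-11,12,14-trimethoxyabieta-8,11,13-trien-20-al
Product: 18 rac-6ξ-(benzyloxy)-11,12,14-trimethoxyabieta-8,11,13-triene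
Conditions: N2H4·H2O, KOH, diethylene glycol, 130 °C then 200 °C
Reagents that add atoms: none
Why: Wolff–Kishner reduction (Huang-Minlon procedure) turns the angular aldehyde into the C-20 methyl group; the aryl methyl ethers and the benzyl ether are stable to the base.

Step 15
Reactants: 18 rac-6ξ-(benzyloxy)-11,12,14-trimethoxyabieta-8,11,13-triene
Product: 20 rac-6ξ,12-dihydroxyabieta-8,12-diene-11,14-dione (6-hydroxyroyleanone), via tetrol 19 (not isolated)
Conditions: BBr3, CH2Cl2, −78 °C to 0 °C; H2O; air, EtOAc, rt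
Reagents that add atoms: none
Why: BBr3 cleaves the three aryl methyl ethers and the benzyl ether (Lewis-acid ether cleavage), and the resulting 11,12,14-trihydroxyarene is autoxidized by air to the hydroxy-p-quinone, which keeps ring C out of the next oxidation.

Step 16
Reactants: 20 rac-6ξ,12-dihydroxyabieta-8,12-diene-11,14-dione
Product: 21 rac-14-hydroxytaxodione [rac-11,14-dihydroxyabieta-7,9(11),13-triene-6,12-dione]
Conditions: Dess–Martin periodinane, NaHCO3, CH2Cl2, rt; Et3N (cat.), rt
Reagents that add atoms: none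
Why: Dess–Martin oxidation of the secondary C-6 alcohol gives the 6-ketone, which rests as its quinone-methide tautomer; C-5, now α to the ketone, should equilibrate to the trans ring fusion, so both C-6 epimers and any cis adduct from step 12 converge.

Step 17
Reactants: 21 rac-14-hydroxytaxodione
Product: 22 (5S,10S)-14-hydroxytaxodione; 23 (5R,10R)-14-hydroxytaxodione (both enantiomers collected)
Conditions: preparative supercritical-fluid chromatography on a chiral stationary phase (amylose tris(3,5-dimethylphenylcarbamate)), CO2/MeOH (0.1% HCO2H)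
Reagents that add atoms: none
Why: Resolution by chromatography on a chiral phase, with no bond made or broken; both fractions are used (22 for the spiro half, 23 for the quinone-methide half), and their absolute configurations are to be assigned by chiroptical comparison with the natural 5S,10S series.

Step 18
Reactants: 22 (5S,10S)-14-hydroxytaxodione
Product: 24 (5S,10S)-11,14-bis(benzyloxy)abieta-7,9(11),13-triene-6,12-dione
Conditions: BnBr, K2CO3, DMF, rt
Reagents that add atoms: benzyl bromide, BrCc1ccccc1
Why: Williamson O-alkylation of the two acidic enolic hydroxyls removes every acidic proton, so that 24 can act only as an electrophile at C-7; which of the ring C oxygens are benzylated is not critical, since all benzyl groups are removed in step 21.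

Step 19
Reactants: 23 (5R,10R)-14-hydroxytaxodione; 24 (5S,10S)-11,14-bis(benzyloxy)abieta-7,9(11),13-triene-6,12-dione
Product: 25 (5S,10S)-11,14-bis(benzyloxy)-12-hydroxy-7ξ-[(5′R,10′R)-11′,14′-dihydroxy-6′,12′-dioxoabieta-7′,9′(11′),13′-trien-7′-yl]abieta-8,11,13-trien-6-one
Conditions: DBU (2.2 equiv), THF (degassed), −20 °C to rt; AcOH
Reagents that add atoms: none
Why: 1,6-Conjugate (vinylogous Michael) addition of a 1,3-dicarbonyl-type carbon nucleophile to a p-quinone methide: the dianion of 23 (extended enolate of the C-6′ ketone, nucleophilic at C-7′ and no longer an acceptor) adds to C-7 of 24, which has no acidic proton and can only be the electrophile, so the halves cannot exchange roles; O-adducts revert, ring C of the acceptor aromatizes, and the C-7 configuration is irrelevant because C-7 is planarized in step 20.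

Step 20
Reactants: 25 C-7/C-7′-linked adduct
Product: 27 (5S,7R,10S)-11,14-bis(benzyloxy)-12-hydroxy-6-oxoabieta-8,11,13-triene spiro-fused at C-7 (O-14′ α; C-7′ β) to the 2H-furan ring O-14′/C-14′/C-8′/C-7′ of (5′R,10′R)-11′-hydroxyabieta-7′,9′(11′),13′-triene-6′,12′-dione, via bis(quinone methide) 26 (not isolated)
Conditions: Ag2O, CH2Cl2, rt, dark
Reagents that add atoms: none
Why: Ag2O oxidizes the 2,6-disubstituted 4-alkylphenol to the p-quinone methide 26 (C-7=C-8), and the neighbouring enolic 14′-OH adds to C-7 in a 5-exo-trig oxa-1,6-addition that restores the aromatic ring C; the quaternary stereocentre C-7 should be set by attack of O-14′ on the α face, anti to the axial C-20 methyl group, which leaves C-7′ on the β face as in the target, and the addition is reversible, so the more stable spiro isomer can be reached.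

Step 21
Reactants: 27 dibenzyl spiro compound
Product: 29 target CNP0568854.1, via leuco hexaphenol 28 (not isolated)
Conditions: H2 (1 atm), Pd/C, EtOAc, rt; filtration under argon; air, rt
Reagents that add atoms: none
Why: Hydrogenolysis removes the two benzyl ethers (and reduces the primed quinone methide to its catechol) under neutral conditions that do not ionize the spiro ether, and air then oxidizes the 11,12,14-triol to the hydroxyquinone and the 6′-oxo catechol to the o-quinone, which tautomerizes to the quinone methide as in the catechol-to-taxodione oxidation; only C-7′ changes, and it returns to sp2.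

**Compound list**

1 | 1,2,4-trimethoxybenzene | COc1ccc(OC)c(OC)c1 | starting material
2 | 2-(2,3,6-trimethoxyphenyl)propan-2-ol | COc1ccc(OC)c(C(C)(C)O)c1OC | intermediate
3 | 2-isopropyl-1,3,4-trimethoxybenzene | COc1ccc(OC)c(C(C)C)c1OC | intermediate
4 | 1-bromo-3-isopropyl-2,4,5-trimethoxybenzene | COc1cc(Br)c(OC)c(C(C)C)c1OC | intermediate
5 | 2-bromo-4-isopropyl-3,5,6-trimethoxybenzaldehyde | COc1c(C=O)c(Br)c(OC)c(C(C)C)c1OC | intermediate
6 | 2-(2-bromo-4-isopropyl-3,5,6-trimethoxyphenyl)acetonitrile | COc1c(CC#N)c(Br)c(OC)c(C(C)C)c1OC | intermediate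
7 | rac-2-(2-bromo-4-isopropyl-3,5,6-trimethoxyphenyl)propanenitrile | COc1c(C(C)C#N)c(Br)c(OC)c(C(C)C)c1OC | intermediate
8 | isobutyronitrile | CC(C)C#N | starting material
9 | 1,3-dibromopropane | BrCCCBr | starting material
10 | 5-bromo-2,2-dimethylpentanenitrile | CC(C)(CCCBr)C#N | intermediate
11 | 5-bromo-2,2-dimethylpentanal | CC(C)(CCCBr)C=O | intermediate
12 | benzyl 6-bromo-3,3-dimethylhex-1-enyl ether (E/Z mixture) | BrCCCC(C)(C)C=COCc1ccccc1 | intermediate
13 | rac-8-(benzyloxy)-2-(2-bromo-4-isopropyl-3,5,6-trimethoxyphenyl)-2,6,6-trimethyloct-7-enenitrile (E/Z mixture) | COc1c(C(C)(C#N)CCCC(C)(C)C=COCc2ccccc2)c(Br)c(OC)c(C(C)C)c1OC | intermediate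
14 | rac-7-[6-(benzyloxy)-4,4-dimethylhex-5-en-1-yl]-3-isopropyl-2,4,5-trimethoxybicyclo[4.2.0]octa-1,3,5-triene-7-carbonitrile | N#CC1(CCCC(C)(C)C=COCc2ccccc2)Cc2c(OC)c(C(C)C)c(OC)c(OC)c21 | intermediate
15 | o-quinodimethane from 14 (not isolated) | C=C1C(OC)=C(C(C)C)C(OC)=C(OC)C1=C(C#N)CCCC(C)(C)C=COCc1ccccc1 | intermediate
16 | rac-6ξ-(benzyloxy)-11,12,14-trimethoxyabieta-8,11,13-triene-20-nitrile (trans A/B) | COc1c(OC)c(C(C)C)c(OC)c2c1[C@@]1(C#N)CCCC(C)(C)[C@@H]1C(OCc1ccccc1)C2 | intermediate
17 | rac-6ξ-(benzyloxy)-11,12,14-trimethoxyabieta-8,11,13-trien-20-al | COc1c(OC)c(C(C)C)c(OC)c2c1[C@@]1(C=O)CCCC(C)(C)[C@@H]1C(OCc1ccccc1)C2 | intermediate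
18 | rac-6ξ-(benzyloxy)-11,12,14-trimethoxyabieta-8,11,13-triene | COc1c(OC)c(C(C)C)c(OC)c2c1[C@@]1(C)CCCC(C)(C)[C@@H]1C(OCc1ccccc1)C2 | intermediate
19 | rac-abieta-8,11,13-triene-6ξ,11,12,14-tetrol (not isolated) | Oc1c(O)c(C(C)C)c(O)c2c1[C@@]1(C)CCCC(C)(C)[C@@H]1C(O)C2 | intermediate
20 | rac-6ξ,12-dihydroxyabieta-8,12-diene-11,14-dione | O=C1C(O)=C(C(C)C)C(=O)C2=C1[C@@]1(C)CCCC(C)(C)[C@@H]1C(O)C2 | intermediate
21 | rac-14-hydroxytaxodione | O=C1C(C(C)C)=C(O)C2=CC(=O)[C@H]3C(C)(C)CCC[C@]3(C)C2=C1O | intermediate
22 | (5S,10S)-14-hydroxytaxodione | O=C1C(C(C)C)=C(O)C2=CC(=O)[C@H]3C(C)(C)CCC[C@]3(C)C2=C1O | intermediate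
23 | (5R,10R)-14-hydroxytaxodione | O=C1C(C(C)C)=C(O)C2=CC(=O)[C@@H]3C(C)(C)CCC[C@@]3(C)C2=C1O | intermediate
24 | (5S,10S)-11,14-bis(benzyloxy)abieta-7,9(11),13-triene-6,12-dione | O=C1C(C(C)C)=C(OCc2ccccc2)C2=CC(=O)[C@H]3C(C)(C)CCC[C@]3(C)C2=C1OCc1ccccc1 | intermediate
25 | C-7/C-7′-linked adduct (unprimed half 5S,10S, 7ξ; primed half 5′R,10′R) | C(c1ccccc1)Oc1c(O)c(C(C)C)c(OCc2ccccc2)c2c1[C@@]1(C)CCCC(C)(C)[C@@H]1C(=O)C2C1=C3C(O)=C(C(C)C)C(=O)C(O)=C3[C@]3(C)CCCC(C)(C)[C@H]3C1=O | intermediate
26 | bis(quinone methide) from 25 (not isolated) | O=C1C(C(C)C)=C(OCc2ccccc2)C2=C(C4=C5C(O)=C(C(C)C)C(=O)C(O)=C5[C@]5(C)CCCC(C)(C)[C@H]5C4=O)C(=O)[C@H]3C(C)(C)CCC[C@]3(C)C2=C1OCc1ccccc1 | intermediate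
27 | spiro compound, 11,14-di-O-benzyl-12-hydroxy arene in the spiro half (5S,7R,10S; 5′R,10′R) | CC(C)c1c(OCc2ccccc2)c2c(c(OCc3ccccc3)c1O)[C@@]1(C)CCCC(C)(C)[C@@H]1C(=O)[C@@]21OC2=C(C(C)C)C(=O)C(O)=C3C2=C1C(=O)[C@@H]1C(C)(C)CCC[C@@]31C | intermediate
28 | leuco hexaphenol (11,12,14-triol; 11′,12′-diol; 7′ξ-H; not isolated) | CC(C)c1c(O)c2c(c(O)c1O)[C@@]1(C)CCCC(C)(C)[C@@H]1C(=O)[C@@]21Oc2c(C(C)C)c(O)c(O)c3c2C1C(=O)[C@@H]1C(C)(C)CCC[C@@]31C | intermediate
29 | CNP0568854.1 | CC(C)C1=C(O)C2=C(C(=O)C1=O)[C@@]1(C)CCCC(C)(C)[C@@H]1C(=O)[C@@]21OC2=C(C(C)C)C(=O)C(O)=C3C2=C1C(=O)[C@@H]1C(C)(C)CCC[C@@]31C | target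

**Count and risks**

Total step count: 21. Longest linear sequence: 18 steps (steps 1–6 and 10–21).

Steps most likely to fail:

Step 19. The bond between the two congested C-7 carbons may be outrun by reversible O-addition, by proton transfer that quenches the dianion, or by self-condensation of 23. The fallback sets out from 23 and returns at 25. Reduction of 23 (Na2S2O4) and silylation (t-BuMe2SiCl, imidazole, DMF) should give (5R,10R)-11,12,14-tris(tert-butyldimethylsilyloxy)abieta-8,11,13-trien-6-one F5. Me3SiOSO2CF3/Et3N should give its 6-trimethylsilyloxy-6-ene (silyl enol ether) F6. Lewis-acid-promoted Mukaiyama-type 1,6-addition of the enol ether to quinone methide 24 (BF3·OEt2 or Sc(OSO2CF3)3, CH2Cl2, −78 °C) should give the silylated C-7/C-7′ adduct F7. Bu4NF followed by air removes the silyl groups and reoxidizes ring C′, giving 25.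

Step 12. The o-quinodimethane may undergo [1,5]-hydrogen shift from the chain methylene or dimerize faster than it cyclizes. The fallback sets out from 4 and returns at 21. Bromine–lithium exchange of 4 (n-BuLi, THF, −78 °C) and BF3·OEt2-assisted opening at the CH2 terminus of 2-(2,6,6-trimethylcyclohex-1-en-1-yl)oxirane F1 (from commercial β-cyclocitral, Me3S+ I−, NaH, DMSO; Corey–Chaykovsky reaction) should give rac-2-(3-isopropyl-2,4,5-trimethoxyphenyl)-1-(2,6,6-trimethylcyclohex-1-en-1-yl)ethan-1-ol F2. Dess–Martin oxidation should give 2-(3-isopropyl-2,4,5-trimethoxyphenyl)-1-(2,6,6-trimethylcyclohex-1-en-1-yl)ethan-1-one F3. Polyphosphoric acid (80 °C) closes ring B by intramolecular Friedel–Crafts conjugate alkylation (C-9 to C-10), and NaOMe/MeOH equilibrates C-5, giving rac-11,12,14-trimethoxyabieta-8,11,13-trien-6-one F4. BBr3 then air gives 21 directly. This fallback closes ring B at C-9–C-10 and gives up the cycloaddition.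

Step 20. The oxidant may attack the enolic quinone-methide half or the benzyl ethers instead of forming the C-7 quinone methide cleanly. The fallback sets out from 25 and returns at 27. α-Bromination of the C-6 ketone at its tertiary benzylic carbon (CuBr2, EtOAc/CHCl3, reflux; C-7′ carries no hydrogen) should give the 7ξ-bromo derivative of 25 F8. AgOSO2CF3 with 2,6-di-tert-butylpyridine (CH2Cl2, −40 °C) ionizes the bromide, and the 14′-OH closes the dihydrofuran by SN1 etherification from the α face, giving 27.

**Further compounds**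

F1 | step 12 | 2-(2,6,6-trimethylcyclohex-1-en-1-yl)oxirane | CC1=C(C2CO2)C(C)(C)CCC1
F2 | step 12 | rac-2-(3-isopropyl-2,4,5-trimethoxyphenyl)-1-(2,6,6-trimethylcyclohex-1-en-1-yl)ethan-1-ol | COc1cc(CC(O)C2=C(C)CCCC2(C)C)c(OC)c(C(C)C)c1OC
F3 | step 12 | 2-(3-isopropyl-2,4,5-trimethoxyphenyl)-1-(2,6,6-trimethylcyclohex-1-en-1-yl)ethan-1-one | COc1cc(CC(=O)C2=C(C)CCCC2(C)C)c(OC)c(C(C)C)c1OC
F4 | step 12 | rac-11,12,14-trimethoxyabieta-8,11,13-trien-6-one | COc1c(OC)c(C(C)C)c(OC)c2c1[C@@]1(C)CCCC(C)(C)[C@@H]1C(=O)C2
F5 | step 19 | (5R,10R)-11,12,14-tris(tert-butyldimethylsilyloxy)abieta-8,11,13-trien-6-one | CC(C)(C)[Si](C)(C)Oc1c(O[Si](C)(C)C(C)(C)C)c(C(C)C)c(O[Si](C)(C)C(C)(C)C)c2c1[C@]1(C)CCCC(C)(C)[C@H]1C(=O)C2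
F6 | step 19 | (5R,10R)-11,12,14-tris(tert-butyldimethylsilyloxy)-6-(trimethylsilyloxy)abieta-6,8,11,13-tetraene | CC(C)(C)[Si](C)(C)Oc1c(O[Si](C)(C)C(C)(C)C)c(C(C)C)c(O[Si](C)(C)C(C)(C)C)c2c1[C@]1(C)CCCC(C)(C)[C@H]1C(O[Si](C)(C)C)=C2
F7 | step 19 | (5S,10S)-11,14-bis(benzyloxy)-12-hydroxy-7ξ-[(5′R,10′R)-11′,12′,14′-tris(tert-butyldimethylsilyloxy)-6′-oxoabieta-8′,11′,13′-trien-7′ξ-yl]abieta-8,11,13-trien-6-one | C(c1ccccc1)Oc1c(O)c(C(C)C)c(OCc2ccccc2)c2c1[C@@]1(C)CCCC(C)(C)[C@@H]1C(=O)C2C1C(=O)[C@@H]3C(C)(C)CCC[C@@]3(C)c3c(O[Si](C)(C)C(C)(C)C)c(O[Si](C)(C)C(C)(C)C)c(C(C)C)c(O[Si](C)(C)C(C)(C)C)c31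
F8 | step 20 | 7ξ-bromo derivative of 25 | C(c1ccccc1)Oc1c(O)c(C(C)C)c(OCc2ccccc2)c2c1[C@@]1(C)CCCC(C)(C)[C@@H]1C(=O)C2(Br)C1=C3C(O)=C(C(C)C)C(=O)C(O)=C3[C@]3(C)CCCC(C)(C)[C@H]3C1=O
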